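The readings are calculated for substances that don't exist, noise included.

Our colleague wants the target from one flask and has three earlier runs to go on.

| setting | violet | ochre | green | flask |
|---|---|---|---|---|
| starting material | 0.17 M | 0.26 M | 0.12 M | 0.12 M |
| gas phase | 6.3 mM (held) | 6.3 mM (held) | 6.3 mM (held) | 6.3 mM (held) |
| free catalyst | 2.4 mM | 2.4 mM | 3.6 mM | 2.4 mM |
| remark | run made earlier | run made earlier | run made earlier |  |
| time |  |  |  | 10 d |

- violet (time / d: target / %, starting material / %): 1.67: 20.3, 80.4; 4.00: 28.0, 70.6; 8.00: 37.7, 63.5; 12.0: 40.2, 58.0
- ochre (time / d: target / %, starting material / %): 1.04: 9.4, 90.3; 2.00: 15.6, 81.5; 5.00: 26.9, 71.7; 12.0: 37.5, 60.7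
- green (time / d: target / %, starting material / %): 3.00: 30.8, 70.5; 6.00: 36.6, 63.0; 10.0: 42.0, 59.1; 12.0: 43.7, 53.8

(each reading ± 1 percentage point)

- at the start none of the gas is dissolved
- steps under discussion: gas phase <-> dissolved gas; starting material + dissolved gas + free catalyst -> free catalyst + target; target -> over-reaction product; 2 free catalyst -> spent catalyst

- spring: doubling the saturation concentration of gas phase, all else as stated
- midnight: doubling the amount of free catalyst, all else as stated
- dusk: doubling the transfer coefficient of the gas phase, all else as stated

1. amount of target at 10 d, in percent of the starting material charged
2. the change that raises the amount of target at 10 d, in percent of the starting material charged most ("none" if none brings more than 2 percentage points) (spring / midnight / dusk / none)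
3. amount of target at 10 d, in percent of the starting material charged, after spring

We call the dose ln([starting material] charged / [starting material] left). Target tracks the loss of starting material: in violet at 12.0 d the two readings sum to 98.2%. The violet and ochre doses look nearly alike, the pseudo-first-order pattern, but ochre, with the larger charge, lags at 12.0 d. That lag gives 0.506 M⁻¹, a reading with the scatter in it: the charge penalty, the dose lost per molar of starting material charged, at that time and with the gas and free catalyst of those two runs.

Midway in time between its readings at 8.00 d and 12.0 d, we take the violet dose as the mean of the two, 0.499. Our flask charges 0.0500 M less, so we add the penalty on that and reach 0.525, which means 40.8% target.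

Green, with more catalyst, left 59.1% at 10.0 d, level with our 59.2%, so we expect little from midnight. We read the penalty as dissolved gas held down by the charge. The flask's penalty, 0.0607, is smaller than its dose, so we expect less from dusk than from spring. Spring doubles the saturation concentration, and dissolved gas enters the step that makes target, so we double the dose and reckon 65.0%.

The forecast gave 40%, spring and 62%, holding that “the reaction is roughly first order in starting material”. The flask gives 41.2%, and spring is best at 25 percentage points, against 4.1 points for dusk and 2.1 points for midnight, reaching 65.8%.

    gas phase ⇌ dissolved gas, rate k1*(csat - [dissolved gas]) (kL = 0.360 h⁻¹)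
    starting material + dissolved gas + free catalyst → free catalyst + target (k = 2300 M⁻² h⁻¹)
    target → over-reaction product (k = 1.30 × 10⁻⁴ h⁻¹)
    2 free catalyst → spent catalyst (k = 36.0 M⁻¹ h⁻¹)

Now take a neighbour charged with 0.48 M of starting material, at the same time. The flask's 57.9% of starting material left is a dose of 0.547. The penalty on the extra charge lowers that to 0.365, so we reckon 69.4% left. The neighbour holds 69.0% of starting material and 30.3% of target.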